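**Retrosynthetic overview**
1. The target is (−)-epigallocatechin 3-O-gallate-(4β→8)-(+)-catechin. The C3–O gallate ester and thirteen benzyl ethers are handled last. The lower flavan (2R,3S) is bought as (+)-catechin and functionalised at C8.
2. Feature used: upper ring A (C4a, C5, C6, C7, C8, C8a, oxygenated at C5, C7 and C8a) is the aromatised form of a 5-oxygenated cyclohexane-1,3-dione. Dione C2 is C4a, and one enol oxygen is O1.
3. Key disconnection: C4–C4a and O1–C2 are made together by iminium-catalysed Michael addition and hemiacetalisation of that dione with the catechin-8-yl propenal. This sets C4, which relays to C3 (anti enolate hydroxylation) and then to C2 (chelate reduction, Mitsunobu inversion).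
4. Ring order: ring A carbocycle (from the triol), then the oxygen heterocycle as lactol and lactone, then ring A aromatised. The lactone is opened by the ring B aryllithium (C2–C1'), and ring C is reclosed at O1–C2.
5. O7 travels as a silyl ether. Unmasking it and oxidising the C7 carbinol gives the trione tautomer of the phloroglucinol. This avoids enolate-based dehydrogenation (β-elimination of O7) and quinone-based dehydrogenation (attack at benzylic C2/C4 of the catechin unit).

Key step: step 7

Assumption: 5-bromo-1,2,3-trimethoxybenzene, 3,4,5-tris(benzyloxy)benzoic acid, (E)-3-(dimethylamino)acrolein and all-cis-cyclohexane-1,3,5-triol are taken as commercial; flavan numbering of the upper unit is kept for all intermediates, ring-opened ones included, and "catechin-8-yl" means the (2R,3S)-3,5,7,3',4'-penta-O-benzylcatechin residue bound through C8.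

**Route**

Step 1
Reactants: 1 (+)-catechin
Product: 2 5,7,3',4'-tetra-O-benzylcatechin (2R,3S; free 3-OH)
Conditions: BnBr (4.5 equiv), K2CO3, DMF, N2, 0 °C → rt
Reagents that add atoms: benzyl bromide, BrCc1ccccc1
Why: Williamson ether synthesis: K2CO3 deprotonates only the four phenols, so the secondary 3-OH stays free and C2 and C3 are not touched.

Step 2
Reactants: 2 5,7,3',4'-tetra-O-benzylcatechin
Product: 3 3,5,7,3',4'-penta-O-benzylcatechin
Conditions: NaH, BnBr, DMF, 0 °C → rt
Reagents that add atoms: benzyl bromide, BrCc1ccccc1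
Why: Williamson ether synthesis on the sodium alkoxide removes the last acidic proton before the lithiation and keeps the lower O3 masked, and therefore unacylated, until the final hydrogenolysis.

Step 3
Reactants: 3 3,5,7,3',4'-penta-O-benzylcatechin
Product: 4 8-bromo-3,5,7,3',4'-penta-O-benzylcatechin
Conditions: NBS (1.0 equiv), CH2Cl2, −78 °C → 0 °C
Reagents that add atoms: N-bromosuccinimide, O=C1CCC(=O)N1Br
Why: Electrophilic aromatic bromination of the trioxygenated ring of benzylated catechins is known to favour C8 over C6, and one equivalent of NBS at low temperature should stop at the monobromide.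

Step 4
Reactants: 4 8-bromo-3,5,7,3',4'-penta-O-benzylcatechin; 5 (E)-3-(dimethylamino)acrolein
Product: 9 (E)-3-(catechin-8-yl)propenal, via aryllithium 6 (not isolated), via lithium alkoxide adduct 7 (not isolated), via vinylogous iminium ion 8 (not isolated)
Conditions: n-BuLi, THF, −78 °C; 5, −78 → 0 °C; then 1 M aq HCl, 0 °C
Reagents that add atoms: water, O
Why: Bromine–lithium exchange, 1,2-addition of the aryllithium to the vinylogous formamide, acid-induced loss of water and hydrolysis of the vinylogous iminium ion (a vinylogous Bouveault-type formylation) should deliver the thermodynamically favoured E-enal in one operation.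

Step 5
Reactants: 10 all-cis-cyclohexane-1,3,5-triol
Product: 11 all-cis-5-(tert-butyldimethylsilyloxy)cyclohexane-1,3-diol
Conditions: TBSCl (0.8 equiv relative to 10), imidazole, DMF, 0 °C → rt
Reagents that add atoms: tert-butyldimethylsilyl chloride, CC(C)(C)[Si](C)(C)Cl
Why: Silyl ether formation with the triol in excess should give mainly the monoether (unreacted triol is washed out with water), and silicon is chosen because this oxygen, the future O7, must later be unmasked in the presence of benzyl ethers.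

Step 6
Reactants: 11 all-cis-5-(tert-butyldimethylsilyloxy)cyclohexane-1,3-diol
Product: 13 5-(tert-butyldimethylsilyloxy)cyclohexane-1,3-dione, via hydroxy ketone 12 (not isolated)
Conditions: 2-iodoxybenzoic acid (IBX, 3 equiv), EtOAc, 75 °C
Reagents that add atoms: none
Why: IBX oxidation of both carbinols, the second being the known conversion of a β-hydroxy ketone into a β-diketone, runs without base, so the β-silyloxy group should not be eliminated, and the product is achiral.

Step 7
Reactants: 9 (E)-3-(catechin-8-yl)propenal; 13 5-(tert-butyldimethylsilyloxy)cyclohexane-1,3-dione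
Product: 16 (4S)-4-(catechin-8-yl)-7-(tert-butyldimethylsilyloxy)-2-hydroxy-2,3,4,6,7,8-hexahydro-5H-chromen-5-one (C2 and C7 as epimer mixtures), via iminium ion 14 (not isolated), via open-chain Michael aldehyde 15 (not isolated)
Conditions: (S)-α,α-diphenylprolinol trimethylsilyl ether (20 mol %), PhCO2H (20 mol %), CH2Cl2 (concentrated), rt
Reagents that add atoms: none
Why: The amine condenses with 9 to the E, s-trans iminium ion 14, the enol of 13 adds through its C2 to the β-carbon (C4–C4a), and hydrolytic release of the catalyst gives aldehyde 15. The enol oxygen of 15 then adds to the aldehyde carbon in a 6-exo-trig hemiacetalisation (O1–C2), which closes the oxygen heterocycle and draws the reversible conjugate addition to the product side. The closest known reaction type is the diarylprolinol-silyl-ether-catalysed Michael addition/hemiacetalisation of cyclic 1,3-diones with cinnamaldehyde-type enals. C4 is set by the catalyst: the CPh2(OSiMe3) group of the S-configured pyrrolidine covers one face of the planar iminium ion, so the dione attacks the open face and the 4S centre (4β-aryl, as in the target) should result, whereas C2 and C7 form as mixtures that are erased in steps 8 and 10. The step needs site selectivity in the nucleophile, 1,4- over 1,2-addition and face selectivity: 13 has one nucleophilic carbon, flanked by both carbonyls, and its O-addition is reversible, iminium activation directs attack to the β-carbon, and the stereocentres of the catechin residue lie far from C4, so the catalyst should dominate. Under these weakly acidic conditions 13 reacts as its enol or enolate, a form in which further deprotonation next to C5, and thus β-elimination of the silyloxy group, is disfavoured.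

Step 8
Reactants: 16 lactol
Product: 17 (4S)-4-(catechin-8-yl)-7-(tert-butyldimethylsilyloxy)-3,4,7,8-tetrahydro-2H-chromene-2,5(6H)-dione (C7 epimer mixture)
Conditions: Dess–Martin periodinane (1.3 equiv), CH2Cl2, 0 °C → rt; filtration through silica
Reagents that add atoms: none
Why: Dess–Martin oxidation of a lactol to the lactone works under neutral conditions that spare the vinylogous ester, the silyl ether and the benzyl ethers, and it removes the C2 epimer mixture.

Step 9
Reactants: 17 silyloxy enol lactone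
Product: 18 (4S)-4-(catechin-8-yl)-7-hydroxy-3,4,7,8-tetrahydro-2H-chromene-2,5(6H)-dione (C7 epimer mixture)
Conditions: HF·pyridine, THF, 0 °C → rt
Reagents that add atoms: none
Why: Fluoride-induced desilylation in an acidic medium frees the C7 carbinol without the basic conditions that would open the enol lactone or start E1cB loss of O7.

Step 10
Reactants: 18 hydroxy enol lactone
Product: 20 (4R)-4-(catechin-8-yl)-5,7-dihydroxychroman-2-one, via trione tautomer 19 (not isolated)
Conditions: Dess–Martin periodinane (1.05 equiv), CH2Cl2, 0 °C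
Reagents that add atoms: none
Why: Dess–Martin oxidation of the β-hydroxy ketone gives trione 19, the keto tautomer of a phloroglucinol, which enolises irreversibly to aromatic ring A, so the missing unsaturation comes from the C7–H/O–H pair, O7 stays in place, the C7 mixture is erased and C4 is untouched (its descriptor becomes R only through changed priorities).

Step 11
Reactants: 20 dihydroxychromanone
Product: 21 (4R)-5,7-bis(benzyloxy)-4-(catechin-8-yl)chroman-2-one
Conditions: BnBr (2.5 equiv), dry K2CO3, DMF, rt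
Reagents that add atoms: benzyl bromide, BrCc1ccccc1
Why: Williamson ether synthesis with dry K2CO3 alkylates both phenols while the non-nucleophilic base leaves the six-membered aryl lactone closed, and C4 carries no acidic proton and keeps its configuration.

Step 12
Reactants: 21 bis(benzyloxy)chromanone
Product: 23 (3R,4R)-5,7-bis(benzyloxy)-4-(catechin-8-yl)-3-hydroxychroman-2-one (3,4-trans), via potassium enolate 22 (not isolated)
Conditions: KN(SiMe3)2 (1.1 equiv), THF, −78 °C; 2-(phenylsulfonyl)-3-phenyloxaziridine, −78 °C; AcOH quench at −78 °C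
Reagents that add atoms: 2-(phenylsulfonyl)-3-phenyloxaziridine, O=S(=O)(c1ccccc1)N1OC1c1ccccc1
Why: Davis oxidation of the lactone enolate: peri strain with the 5-benzyloxy group holds the C4 aryl residue pseudo-axial, where it blocks one face of the enolate, so oxygen is delivered anti to it and the 3,4-trans (3R) alcohol should form, while −78 °C keeps the aryl ester enolate from fragmenting to a ketene.

Step 13
Reactants: 24 5-bromo-1,2,3-trimethoxybenzene
Product: 25 5-bromobenzene-1,2,3-triol
Conditions: BBr3 (3.5 equiv), CH2Cl2, −78 °C → rt; then H2O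
Reagents that add atoms: none
Why: Lewis-acid ether cleavage: BBr3 demethylates all three aryl methyl ethers and does not affect the aryl bromide.

Step 14
Reactants: 25 5-bromobenzene-1,2,3-triol
Product: 26 5-bromo-1,2,3-tris(benzyloxy)benzene
Conditions: BnBr (3.5 equiv), K2CO3, DMF, rt → 50 °C
Reagents that add atoms: benzyl bromide, BrCc1ccccc1
Why: Threefold Williamson ether synthesis installs the same hydrogenolysable groups as elsewhere and removes all acidic protons before the lithiation.

Step 15
Reactants: 23 3-hydroxychromanone; 26 5-bromo-1,2,3-tris(benzyloxy)benzene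
Product: 29 (3R,4R)-hydroxy ketone: 3-[2,4-bis(benzyloxy)-6-hydroxyphenyl]-3-(catechin-8-yl)-2-hydroxy-1-[3,4,5-tris(benzyloxy)phenyl]propan-1-one, via aryllithium 27 (not isolated), via tetrahedral dilithium adduct 28 (not isolated)
Conditions: 26 (2.3 equiv), n-BuLi (2.2 equiv), THF, −78 °C; then 23, −78 °C; AcOH, −78 °C → rt
Reagents that add atoms: none
Why: Bromine–lithium exchange gives 27, of which the first equivalent deprotonates the 3-OH and the second adds to the lactone carbonyl (nucleophilic acyl substitution via 28, C2–C1' bond), and the ketone set free with the C8a phenoxide should resist a second addition at −78 °C because of the neighbouring alkoxide, its conjugation with the electron-rich aryl ring and the bulky C4 substituent, with C3 and C4 untouched.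

Step 16
Reactants: 29 hydroxy ketone
Product: 30 (2S,3R,4R)-2,3-anti diol: 3-[2,4-bis(benzyloxy)-6-hydroxyphenyl]-3-(catechin-8-yl)-1-[3,4,5-tris(benzyloxy)phenyl]propane-1,2-diol
Conditions: Zn(BH4)2 (stock solution in Et2O), Et2O/CH2Cl2, −30 → 0 °C; then H2O
Reagents that add atoms: none
Why: Chelation-controlled (Cram-chelate) reduction: zinc binds the ketone oxygen and O3 in a five-membered chelate, hydride enters from the side of the small C3–H and not of the diarylmethyl group, and the 2,3-anti diol with the 2S carbinol should result.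

Step 17
Reactants: 30 anti diol
Product: 32 5,7,3',4',5'-penta-O-benzyl-epigallocatechin-(4β→8)-penta-O-benzylcatechin (upper unit 2R,3R,4R; free upper 3-OH), via oxyphosphonium phenoxide 31 (not isolated)
Conditions: PPh3, DIAD (slow addition), toluene, 0 °C
Reagents that add atoms: none
Why: Intramolecular Mitsunobu etherification: the benzylic C2–OH, less hindered than the 3-OH next to the diarylmethyl carbon, is activated as oxyphosphonium ion 31 and displaced by the acidic C8a phenol in a 6-exo-tet SN2 closure with inversion (2S to 2R), which gives the 2,3-cis-3,4-trans ring C, and the apolar solvent and low temperature work against ionisation at C2.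

Step 18
Reactants: 32 decabenzyl dimer with free upper 3-OH; 33 3,4,5-tris(benzyloxy)benzoic acid
Product: 35 trideca-O-benzyl ether of the target (upper 3-O-[3,4,5-tris(benzyloxy)benzoyl] ester), via O-acylisourea 34 (not isolated)
Conditions: 33 (3 equiv), DCC, DMAP, CH2Cl2, rt
Reagents that add atoms: none
Why: DMAP-catalysed Steglich esterification acylates the only free hydroxyl, the hindered axial upper 3-OH, with retention because the C3–O bond is not broken.

Step 19
Reactants: 35 trideca-O-benzyl ether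
Product: 36 epigallocatechin 3-O-gallate-(4β→8)-catechin (target, CNP0129434.1)
Conditions: H2 (1 atm), Pd(OH)2/C, THF/MeOH/H2O, rt
Reagents that add atoms: none
Why: Catalytic hydrogenolysis cleaves all thirteen benzyl ethers under neutral conditions in which the gallate ester, the interflavan C4–C8 bond and the five stereocentres persist.

**Compound list**
1 | (+)-catechin | O[C@H]1Cc2c(O)cc(O)cc2O[C@@H]1c1ccc(O)c(O)c1 | starting material
2 | 5,7,3',4'-tetra-O-benzylcatechin | c2c(OCc9ccccc9)cc(OCc9ccccc9)c3c2O[C@H](c4ccc(OCc9ccccc9)c(OCc9ccccc9)c4)[C@@H](O)C3 | intermediate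
3 | 3,5,7,3',4'-penta-O-benzylcatechin | c2c(OCc9ccccc9)cc(OCc9ccccc9)c3c2O[C@H](c4ccc(OCc9ccccc9)c(OCc9ccccc9)c4)[C@@H](OCc9ccccc9)C3 | intermediate
4 | 8-bromo-penta-O-benzylcatechin | Brc2c(OCc9ccccc9)cc(OCc9ccccc9)c3c2O[C@H](c4ccc(OCc9ccccc9)c(OCc9ccccc9)c4)[C@@H](OCc9ccccc9)C3 | intermediate
5 | (E)-3-(dimethylamino)acrolein | CN(C)/C=C/C=O | starting material
6 | 8-lithio-penta-O-benzylcatechin | [Li]c2c(OCc9ccccc9)cc(OCc9ccccc9)c3c2O[C@H](c4ccc(OCc9ccccc9)c(OCc9ccccc9)c4)[C@@H](OCc9ccccc9)C3 | intermediate (not isolated)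
7 | lithium (E)-1-(catechin-8-yl)-3-(dimethylamino)prop-2-en-1-olate (carbinol centre uncontrolled) | [Li]OC(/C=C/N(C)C)c2c(OCc9ccccc9)cc(OCc9ccccc9)c3c2O[C@H](c4ccc(OCc9ccccc9)c(OCc9ccccc9)c4)[C@@H](OCc9ccccc9)C3 | intermediate (not isolated)
8 | N,N-dimethyl-(E)-3-(catechin-8-yl)prop-2-en-1-iminium ion | C[N+](C)=C/C=C/c2c(OCc9ccccc9)cc(OCc9ccccc9)c3c2O[C@H](c4ccc(OCc9ccccc9)c(OCc9ccccc9)c4)[C@@H](OCc9ccccc9)C3 | intermediate (not isolated)
9 | (E)-3-(catechin-8-yl)propenal | O=C/C=C/c2c(OCc9ccccc9)cc(OCc9ccccc9)c3c2O[C@H](c4ccc(OCc9ccccc9)c(OCc9ccccc9)c4)[C@@H](OCc9ccccc9)C3 | intermediate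
10 | all-cis-cyclohexane-1,3,5-triol | O[C@H]1C[C@@H](O)C[C@@H](O)C1 | starting material
11 | all-cis-5-(tert-butyldimethylsilyloxy)cyclohexane-1,3-diol | CC(C)(C)[Si](C)(C)O[C@H]1C[C@@H](O)C[C@@H](O)C1 | intermediate
12 | cis-3-hydroxy-5-(tert-butyldimethylsilyloxy)cyclohexanone (racemic, one enantiomer drawn) | CC(C)(C)[Si](C)(C)O[C@H]1C[C@@H](O)CC(=O)C1 | intermediate (not isolated)
13 | 5-(tert-butyldimethylsilyloxy)cyclohexane-1,3-dione | CC(C)(C)[Si](C)(C)OC1CC(=O)CC(=O)C1 | intermediate
14 | iminium ion of 9 and (S)-α,α-diphenylprolinol trimethylsilyl ether | C[Si](C)(C)OC(c1ccccc1)(c1ccccc1)[C@@H]1CCC[N+]1=C/C=C/c2c(OCc9ccccc9)cc(OCc9ccccc9)c3c2O[C@H](c4ccc(OCc9ccccc9)c(OCc9ccccc9)c4)[C@@H](OCc9ccccc9)C3 | intermediate (not isolated)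
15 | (3S)-3-(catechin-8-yl)-3-[2-hydroxy-6-oxo-4-(tert-butyldimethylsilyloxy)cyclohex-1-enyl]propanal | O=CC[C@@H](c2c(OCc9ccccc9)cc(OCc9ccccc9)c3c2O[C@H](c4ccc(OCc9ccccc9)c(OCc9ccccc9)c4)[C@@H](OCc9ccccc9)C3)C7=C(O)CC(O[Si](C)(C)C(C)(C)C)CC7=O | intermediate (not isolated)
16 | (4S)-lactol, C2 and C7 mixtures | OC1C[C@@H](c2c(OCc9ccccc9)cc(OCc9ccccc9)c3c2O[C@H](c4ccc(OCc9ccccc9)c(OCc9ccccc9)c4)[C@@H](OCc9ccccc9)C3)C7=C(O1)CC(O[Si](C)(C)C(C)(C)C)CC7=O | intermediate
17 | (4S)-7-silyloxy enol lactone, C7 mixture | O=C1C[C@@H](c2c(OCc9ccccc9)cc(OCc9ccccc9)c3c2O[C@H](c4ccc(OCc9ccccc9)c(OCc9ccccc9)c4)[C@@H](OCc9ccccc9)C3)C7=C(O1)CC(O[Si](C)(C)C(C)(C)C)CC7=O | intermediate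
18 | (4S)-7-hydroxy enol lactone, C7 mixture | O=C1C[C@@H](c2c(OCc9ccccc9)cc(OCc9ccccc9)c3c2O[C@H](c4ccc(OCc9ccccc9)c(OCc9ccccc9)c4)[C@@H](OCc9ccccc9)C3)C7=C(O1)CC(O)CC7=O | intermediate
19 | (4S)-4-(catechin-8-yl)-3,4-dihydro-2H-chromene-2,5,7(6H,8H)-trione | O=C1C[C@@H](c2c(OCc9ccccc9)cc(OCc9ccccc9)c3c2O[C@H](c4ccc(OCc9ccccc9)c(OCc9ccccc9)c4)[C@@H](OCc9ccccc9)C3)C7=C(O1)CC(=O)CC7=O | intermediate (not isolated)
20 | (4R)-4-(catechin-8-yl)-5,7-dihydroxychroman-2-one | O=C1C[C@@H](c2c(OCc9ccccc9)cc(OCc9ccccc9)c3c2O[C@H](c4ccc(OCc9ccccc9)c(OCc9ccccc9)c4)[C@@H](OCc9ccccc9)C3)c7c(O1)cc(O)cc7O | intermediate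
21 | (4R)-5,7-bis(benzyloxy)-4-(catechin-8-yl)chroman-2-one | O=C1C[C@@H](c2c(OCc9ccccc9)cc(OCc9ccccc9)c3c2O[C@H](c4ccc(OCc9ccccc9)c(OCc9ccccc9)c4)[C@@H](OCc9ccccc9)C3)c7c(O1)cc(OCc9ccccc9)cc7OCc9ccccc9 | intermediate
22 | potassium enolate of 21 | [K]OC1=C[C@@H](c2c(OCc9ccccc9)cc(OCc9ccccc9)c3c2O[C@H](c4ccc(OCc9ccccc9)c(OCc9ccccc9)c4)[C@@H](OCc9ccccc9)C3)c7c(O1)cc(OCc9ccccc9)cc7OCc9ccccc9 | intermediate (not isolated)
23 | (3R,4R)-5,7-bis(benzyloxy)-4-(catechin-8-yl)-3-hydroxychroman-2-one | O=C1[C@H](O)[C@@H](c2c(OCc9ccccc9)cc(OCc9ccccc9)c3c2O[C@H](c4ccc(OCc9ccccc9)c(OCc9ccccc9)c4)[C@@H](OCc9ccccc9)C3)c7c(O1)cc(OCc9ccccc9)cc7OCc9ccccc9 | intermediate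
24 | 5-bromo-1,2,3-trimethoxybenzene | COc1cc(Br)cc(OC)c1OC | starting material
25 | 5-bromobenzene-1,2,3-triol | Oc1cc(Br)cc(O)c1O | intermediate
26 | 5-bromo-1,2,3-tris(benzyloxy)benzene | Brc1cc(OCc2ccccc2)c(OCc2ccccc2)c(OCc2ccccc2)c1 | intermediate
27 | 3,4,5-tris(benzyloxy)phenyllithium | [Li]c1cc(OCc2ccccc2)c(OCc2ccccc2)c(OCc2ccccc2)c1 | intermediate (not isolated)
28 | dilithium salt of the 2-aryl-2,3-dihydroxychroman adduct (C2 uncontrolled) | [Li]OC1(c8cc(OCc9ccccc9)c(OCc9ccccc9)c(OCc9ccccc9)c8)[C@H](O[Li])[C@@H](c2c(OCc9ccccc9)cc(OCc9ccccc9)c3c2O[C@H](c4ccc(OCc9ccccc9)c(OCc9ccccc9)c4)[C@@H](OCc9ccccc9)C3)c7c(O1)cc(OCc9ccccc9)cc7OCc9ccccc9 | intermediate (not isolated)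
29 | (3R,4R)-hydroxy ketone with free C8a phenol | O=C(c8cc(OCc9ccccc9)c(OCc9ccccc9)c(OCc9ccccc9)c8)[C@H](O)[C@@H](c2c(OCc9ccccc9)cc(OCc9ccccc9)c3c2O[C@H](c4ccc(OCc9ccccc9)c(OCc9ccccc9)c4)[C@@H](OCc9ccccc9)C3)c7c(O)cc(OCc9ccccc9)cc7OCc9ccccc9 | intermediate
30 | (2S,3R,4R)-2,3-anti diol with free C8a phenol | O[C@@H](c8cc(OCc9ccccc9)c(OCc9ccccc9)c(OCc9ccccc9)c8)[C@H](O)[C@@H](c2c(OCc9ccccc9)cc(OCc9ccccc9)c3c2O[C@H](c4ccc(OCc9ccccc9)c(OCc9ccccc9)c4)[C@@H](OCc9ccccc9)C3)c7c(O)cc(OCc9ccccc9)cc7OCc9ccccc9 | intermediate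
31 | C2-oxyphosphonium phenoxide zwitterion of 30 | c1ccccc1[P+](c1ccccc1)(c1ccccc1)O[C@@H](c8cc(OCc9ccccc9)c(OCc9ccccc9)c(OCc9ccccc9)c8)[C@H](O)[C@@H](c2c(OCc9ccccc9)cc(OCc9ccccc9)c3c2O[C@H](c4ccc(OCc9ccccc9)c(OCc9ccccc9)c4)[C@@H](OCc9ccccc9)C3)c7c([O-])cc(OCc9ccccc9)cc7OCc9ccccc9 | intermediate (not isolated)
32 | penta-O-benzyl-epigallocatechin-(4β→8)-penta-O-benzylcatechin, free upper 3-OH | O[C@@H]1[C@@H](c2c(OCc9ccccc9)cc(OCc9ccccc9)c3c2O[C@H](c4ccc(OCc9ccccc9)c(OCc9ccccc9)c4)[C@@H](OCc9ccccc9)C3)c7c(OCc9ccccc9)cc(OCc9ccccc9)cc7O[C@@H]1c8cc(OCc9ccccc9)c(OCc9ccccc9)c(OCc9ccccc9)c8 | intermediate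
33 | 3,4,5-tris(benzyloxy)benzoic acid | O=C(O)c1cc(OCc2ccccc2)c(OCc2ccccc2)c(OCc2ccccc2)c1 | starting material
34 | O-[3,4,5-tris(benzyloxy)benzoyl]-N,N'-dicyclohexylisourea | O=C(OC(=NC1CCCCC1)NC1CCCCC1)c1cc(OCc2ccccc2)c(OCc2ccccc2)c(OCc2ccccc2)c1 | intermediate (not isolated)
35 | trideca-O-benzyl ether of the target | O=C(O[C@@H]1[C@@H](c2c(OCc9ccccc9)cc(OCc9ccccc9)c3c2O[C@H](c4ccc(OCc9ccccc9)c(OCc9ccccc9)c4)[C@@H](OCc9ccccc9)C3)c7c(OCc9ccccc9)cc(OCc9ccccc9)cc7O[C@@H]1c8cc(OCc9ccccc9)c(OCc9ccccc9)c(OCc9ccccc9)c8)c1cc(OCc9ccccc9)c(OCc9ccccc9)c(OCc9ccccc9)c1 | intermediate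
36 | epigallocatechin 3-O-gallate-(4β→8)-catechin | O=C(O[C@@H]1[C@@H](c2c(O)cc(O)c3c2O[C@H](c2ccc(O)c(O)c2)[C@@H](O)C3)c2c(O)cc(O)cc2O[C@@H]1c1cc(O)c(O)c(O)c1)c1cc(O)c(O)c(O)c1 | target

**Step count**
Total step count: 19. Longest linear sequence: 15 steps from (+)-catechin (steps 1–4, 7–12, 15–19).

**Steps most likely to fail**

Step 7. The iminium ion of a 2,4,6-trioxygenated, doubly ortho-substituted cinnamaldehyde is strongly donor-stabilised. C–C bond formation may therefore be slow and reversible. Retro-Michael equilibration could erode the face selectivity, and the catalyst could be tied up by condensation with the dione.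
The fallback is oxidative N-heterocyclic-carbene catalysis, and it again sets out from 9 and 13. The reagents are a chiral aminoindanol-derived N-mesityltriazolium salt (10 mol %), a catalytic amine base and 3,3',5,5'-tetra-tert-butyldiphenoquinone (1 equiv) in toluene. They raise the enal to the acyl oxidation level on the catalyst. This acceptor is much more electrophilic, takes up C2 of the dione at the β-carbon, and is then released by irreversible O-acylation of the enol oxygen. The catalyst enantiomer is chosen for the 4S centre. The product is the enol lactone itself, so the route is rejoined at 17 and step 8 is saved. No compound outside the list is made (line F0).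

Step 10. Dehydration of the β-hydroxy ketone (loss of O7, leading to a 7-deoxygenated aromatic ring) may compete with oxidation. The periodinane may also oxidise the freshly formed electron-rich phenol further.
The fallback is a C–C dehydrogenation with O7 still silylated (Saegusa–Ito oxidation), and it sets out from 17. Me3SiOTf/Et3N in CH2Cl2 at 0 °C should give the 5-(trimethylsilyloxy)diene F1 by soft enolisation without a free enolate. Pd(OAc)2 (1 equiv, divalent palladium) in MeCN then removes the C6 and C7 hydrogens, as is known for β-alkoxy ketones that give vinylogous esters. Tautomerisation leads to the 5-hydroxy-7-silyloxychroman-2-one F2. HF·pyridine cleaves the aryl silyl ether, and the route is rejoined at 20.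

Step 17. Three processes may interfere with clean inversion, and each would lead to the wrong ring or to the 2,3-trans isomer:
- ionisation of the activated, alkoxy-stabilised benzylic centre;
- activation of the 3-OH in place of the 2-OH;
- epoxide formation from the 1,2-diol.

The fallback is an acid-catalysed orthoester cyclisation, and it sets out from 30. HC(OEt)3 and catalytic pyridinium p-toluenesulfonate in ClCH2CH2Cl at 55 °C tie both hydroxyls into the cyclic 2-ethoxy-1,3-dioxolane F3. After acid-induced loss of ethanol, the C8a phenol opens the activated ring at benzylic C2 with inversion. Neither epoxide formation nor attack at C3 is then possible. The product is the flavan 3-O-formate F4. K2CO3 in MeOH/CH2Cl2 removes the formate, and the route is rejoined at 32.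

**Further compounds**
F0 | step 7 | none | none
F1 | step 10 | (4S)-4-(catechin-8-yl)-7-(tert-butyldimethylsilyloxy)-5-(trimethylsilyloxy)-3,4,7,8-tetrahydro-2H-chromen-2-one (C7 mixture) | O=C1C[C@@H](c2c(OCc9ccccc9)cc(OCc9ccccc9)c3c2O[C@H](c4ccc(OCc9ccccc9)c(OCc9ccccc9)c4)[C@@H](OCc9ccccc9)C3)C7=C(O1)CC(O[Si](C)(C)C(C)(C)C)C=C7O[Si](C)(C)C
F2 | step 10 | (4R)-4-(catechin-8-yl)-5-hydroxy-7-(tert-butyldimethylsilyloxy)chroman-2-one | O=C1C[C@@H](c2c(OCc9ccccc9)cc(OCc9ccccc9)c3c2O[C@H](c4ccc(OCc9ccccc9)c(OCc9ccccc9)c4)[C@@H](OCc9ccccc9)C3)c7c(O1)cc(O[Si](C)(C)C(C)(C)C)cc7O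
F3 | step 17 | cyclic 2-ethoxy-1,3-dioxolane (orthoformate) of diol 30, orthoester carbon uncontrolled | CCOC1O[C@@H](c8cc(OCc9ccccc9)c(OCc9ccccc9)c(OCc9ccccc9)c8)[C@H](O1)[C@@H](c2c(OCc9ccccc9)cc(OCc9ccccc9)c3c2O[C@H](c4ccc(OCc9ccccc9)c(OCc9ccccc9)c4)[C@@H](OCc9ccccc9)C3)c7c(O)cc(OCc9ccccc9)cc7OCc9ccccc9
F4 | step 17 | upper 3-O-formate of 32 | O=CO[C@@H]1[C@@H](c2c(OCc9ccccc9)cc(OCc9ccccc9)c3c2O[C@H](c4ccc(OCc9ccccc9)c(OCc9ccccc9)c4)[C@@H](OCc9ccccc9)C3)c7c(OCc9ccccc9)cc(OCc9ccccc9)cc7O[C@@H]1c8cc(OCc9ccccc9)c(OCc9ccccc9)c(OCc9ccccc9)c8
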